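Numbering (ring carbons in SMILES order): C1 CHOMe, C2, C3, C4 CH-iPr, C5 quaternary, C6, C7, C8 CMe, C9, C10, C11 C(OH)Me, C12 CHOH, C13, C14 CHBr, C15 bridge CH2. Ring A = C8, C9, C11–C14; ring B = C5–C10; α is the face of rings A and B that bears the C8 methyl, β the face of H9 and C15.
Enabling feature: C1, C2, C3, C4, C5, C10 and C15 form a norbornane (bridgeheads C2, C5) whose endo valences at C1 and C3 point at each other. One more bond, C1–C3, therefore gives a nortricyclene with C5 as apex, and the oxygen on C1 marks exactly this bond for later heterolysis.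
Cuts, in retrosynthetic order: C11–O and C12–O (epoxide), C1–OCH3, C11–CH3, C11=O (allylic C–H), C14–Br, C9–C10 (aldol), C8–CH3, C7–C8, C6–C7, C4–iPr with re-formation of C1–C3, then C1–C3 and C2–C3 together (carbenoid), finally C5–C10 and C5–C15 (malonate alkylation).
Forward: cyclopentene (C5, C10, C1, C2, C15), then the cage in one (2+1) addition (cyclopropane plus both five-membered rings through C3–C4), then the norbornenone by breaking C1–C3. Ring A is attached as cyclohexane-1,3-dione on a two-carbon arm, ring B is closed by aldol condensation, and ring A is functionalised last.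
Stereochemistry: C5 from asymmetric hydroboration relayed by lactonisation; C1–C3 of the cage from C5; C4 by exo hydrogenation; C8 by a catalyst-controlled dione reduction; C9 and C10 by equilibration; C14 by radical hydrogen delivery; C1 by exo hydride; C11 and C12 by β-epoxidation and diaxial opening.

Key step: step 7

Assumption: the sense of induction of (−)-Ipc2BH on the cyclopentene diester (cis-alkene model) and of the (S,S)-ruthenium catalyst on the triketone (carbinol S, hydride anti to the axial C8 methyl) follows the usual models; if either is reversed, the mirror-image reagent is used and nothing else changes.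

Step 1
Reactants: 1 dimethyl malonate; 2 cis-1,4-dichlorobut-2-ene
Product: 3 dimethyl cyclopent-3-ene-1,1-dicarboxylate
Conditions: LiH, DMF, 0 °C to rt
Reagents that add atoms: none
Why: Double malonate alkylation: after the first SN2 step the Z-alkene holds the second allylic chloride next to the malonate anion, so 5-exo-tet closure to the cyclopentene (C5, C10, C1, C2, C15) should outrun SN2' closure to a vinylcyclopropane.

Step 2
Reactants: 3 dimethyl cyclopent-3-ene-1,1-dicarboxylate
Product: 4 dimethyl (3S)-3-hydroxycyclopentane-1,1-dicarboxylate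
Conditions: (−)-Ipc2BH, THF, −25 °C; then 30% H2O2, aq. Na2CO3, 0 °C
Reagents that add atoms: hydrogen peroxide, OO
Why: Asymmetric hydroboration–oxidation of a cis-disubstituted ring alkene: the two faces of 3 are homotopic, so the pinene-derived borane only has to tell the two enantiotopic alkene carbons apart, and the cis-alkene model places boron (then OH, with retention) on C1 with S configuration.

Step 3
Reactants: 4 dimethyl (3S)-3-hydroxycyclopentane-1,1-dicarboxylate
Product: 5 methyl (1S,4R)-3-oxo-2-oxabicyclo[2.2.1]heptane-4-carboxylate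
Conditions: TsOH·H2O (5 mol %), toluene, reflux, MeOH distilled off
Reagents that add atoms: none
Why: Acid-catalysed transesterification (lactonisation): only the ester on the ring face of the C1 oxygen can form the bridged γ-lactone, so the carbinol centre tells the two diastereotopic esters apart and makes C5 a defined stereocentre (lactone carbonyl = C4, remaining ester = C6).

Step 4
Reactants: 5 methyl (1S,4R)-3-oxo-2-oxabicyclo[2.2.1]heptane-4-carboxylate
Product: 7 (1S)-1-(methoxycarbonyl)-3-oxocyclopentane-1-carboxylic acid, via lithium hydroxy carboxylate 6 (not isolated)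
Conditions: LiOH (1.0 equiv), THF/H2O, 0 °C; then TEMPO (cat.), KBr (cat.), NaOCl, aq. NaHCO3, 0 °C; HCl to pH 3
Reagents that add atoms: lithium hydroxide, [Li+].[OH-]
Why: Saponification followed by nitroxyl-catalysed hypochlorite oxidation: hydroxide should open the strained bridged lactone faster than it attacks the hindered methyl ester, and oxidising the carboxylate salt in the same pot removes the alcohol before it can relactonise, C5 being untouched.

Step 5
Reactants: 7 (1S)-1-(methoxycarbonyl)-3-oxocyclopentane-1-carboxylic acid
Product: 9 (1S)-3-(tert-butyldimethylsilyloxy)-1-(methoxycarbonyl)cyclopent-3-ene-1-carboxylic acid, via bis-silylated keto acid 8 (not isolated)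
Conditions: TBSOTf (2.2 equiv), Et3N, CH2Cl2, −78 to 0 °C; then K2CO3, THF/H2O, 0 °C; pH 5 buffer
Reagents that add atoms: tert-butyldimethylsilyl triflate, CC(C)(C)[Si](C)(C)OS(=O)(=O)C(F)(F)F
Why: Soft enolisation with silyl triflate and amine: C2 is unhindered whereas C10 is neopentyl next to quaternary C5, so both the rate of proton loss and enol ether stability point to C1=C2, and brief carbonate hydrolysis then frees only the far more labile silyl ester.

Step 6
Reactants: 9 (1S)-3-(tert-butyldimethylsilyloxy)-1-(methoxycarbonyl)cyclopent-3-ene-1-carboxylic acid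
Product: 11 methyl (1S)-3-(tert-butyldimethylsilyloxy)-1-(diazoacetyl)cyclopent-3-ene-1-carboxylate, via acid chloride 10 (not isolated)
Conditions: 1-chloro-N,N,2-trimethylprop-1-en-1-amine, CH2Cl2, 0 °C; then CH2N2 (excess), Et2O, 0 °C
Reagents that add atoms: diazomethane, C=[N+]=[N-]
Why: The α-chloroenamine makes the acid chloride without releasing HCl, which spares the acid-labile enol ether, and acylation of excess diazomethane (first stage of the Arndt–Eistert sequence) gives the diazoketone C4(=O)–C3HN2; C5 has no α-hydrogen, so no ketene can form.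

Step 7
Reactants: 11 methyl (1S)-3-(tert-butyldimethylsilyloxy)-1-(diazoacetyl)cyclopent-3-ene-1-carboxylate
Product: 12 methyl 1-(tert-butyldimethylsilyloxy)-3-oxotricyclo[2.2.1.0(2,6)]heptane-4-carboxylate
Conditions: Rh2(OAc)4 (1 mol %), CH2Cl2, rt, slow addition of 11
Reagents that add atoms: none
Why: Rh2(OAc)4 expels N2 from 11 to give an electrophilic rhodium carbenoid at C3, which adds to the electron-rich C1=C2 enol ether in one concerted, asynchronous (2+1) event, C2–C3 bonding running ahead while the silyloxy group carries the developing positive charge at C1. The closest known reaction types are the metal-carbenoid cyclisation of cyclopent-3-enyl diazomethyl ketones to nortricyclanones and the carbenoid cyclopropanation of silyl enol ethers to donor–acceptor cyclopropanes. The three-membered ring C1–C2–C3 closes by cycloaddition, and the same two bonds bridge the cyclopentene, C1–C3 closing the ring C3–C4–C5–C10–C1 and C2–C3 closing the ring C3–C4–C5–C15–C2. The two-atom acyl arm on C5 can reach only the ring face on which it stands, so the single stereocentre C5 fixes C1, C2 and C3. The step needs cyclopropanation to beat C–H insertion, ylide formation and carbene dimerisation. This is secured by the nucleophilic alkene held a few ångström away, by the lack of any activated C–H within five-membered reach (C6 is an ester carbonyl) and by slow addition; a C1=C10 regioisomer of the enol ether could not give a cage.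

Step 8
Reactants: 12 methyl 1-(tert-butyldimethylsilyloxy)-3-oxotricyclo[2.2.1.0(2,6)]heptane-4-carboxylate; 13 isopropylmagnesium chloride
Product: 15 methyl 2-isopropyl-5-oxobicyclo[2.2.1]hept-2-ene-1-carboxylate, via tertiary cyclopropyl carbinol 14 (not isolated)
Conditions: CeCl3, THF, −78 °C; then 1 M HCl, THF, 0 °C to rt
Reagents that add atoms: none
Why: Organocerium 1,2-addition followed by acid-triggered cyclopropylcarbinyl-to-homoallyl fragmentation: the weakly basic cerium reagent should add to the non-enolisable C4 ketone (from the side away from the silyloxy group) faster than to the ester or by β-hydride transfer, and on protonation water leaves C4 while the C1–C3 bond, the one pushed by the C1 oxygen, breaks to give C3=C4 and the C1 ketone, with C2–C3 left intact.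

Step 9
Reactants: 15 methyl 2-isopropyl-5-oxobicyclo[2.2.1]hept-2-ene-1-carboxylate
Product: 16 methyl 2-endo-isopropyl-5-oxobicyclo[2.2.1]heptane-1-carboxylate
Conditions: H2 (1 atm), 10% Pd/C, EtOAc, rt
Reagents that add atoms: none
Why: Heterogeneous hydrogenation of a norbornene delivers both hydrogens from the exo face (the side of the C15 bridge), which turns the isopropyl group on C4 into the endo position of the target; ketone and ester are inert.

Step 10
Reactants: 16 methyl 2-endo-isopropyl-5-oxobicyclo[2.2.1]heptane-1-carboxylate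
Product: 17 4-(hydroxymethyl)-5-endo-isopropylbicyclo[2.2.1]heptan-2-endo-ol
Conditions: LiAlH4, THF, 0 °C to rt
Reagents that add atoms: none
Why: Hydride reduction takes the bridgehead ester C6 to the primary alcohol; the C1 ketone is reduced too (exo attack, endo alcohol), which is accepted because the next step restores it.

Step 11
Reactants: 17 4-(hydroxymethyl)-5-endo-isopropylbicyclo[2.2.1]heptan-2-endo-ol
Product: 18 2-endo-isopropyl-5-oxobicyclo[2.2.1]heptane-1-carbaldehyde
Conditions: Dess–Martin periodinane (2.4 equiv), NaHCO3, CH2Cl2, rt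
Reagents that add atoms: none
Why: Dess–Martin oxidation of both alcohols under near-neutral conditions gives the C6 aldehyde, which cannot epimerise because C5 is quaternary, and returns the C1 ketone.

Step 12
Reactants: 18 2-endo-isopropyl-5-oxobicyclo[2.2.1]heptane-1-carbaldehyde
Product: 20 (2-endo-isopropyl-5-oxobicyclo[2.2.1]hept-1-yl)acetaldehyde, via methyl enol ether 19 (not isolated)
Conditions: Ph3P(CH2OMe)Cl, KOtBu (1.1 equiv each), THF, −78 to 0 °C; then 2 M HCl, THF, rt
Reagents that add atoms: (methoxymethyl)triphenylphosphonium chloride, COC[P+](c1ccccc1)(c1ccccc1)c1ccccc1.[Cl-]; water, O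
Why: Wittig methoxymethylenation and enol ether hydrolysis (one-carbon homologation): about one equivalent of ylide reacts with the aldehyde far faster than with the ketone and adds C7.

Step 13
Reactants: 20 (2-endo-isopropyl-5-oxobicyclo[2.2.1]hept-1-yl)acetaldehyde; 21 cyclohexane-1,3-dione
Product: 23 2-[2-(2-endo-isopropyl-5-oxobicyclo[2.2.1]hept-1-yl)ethyl]cyclohexane-1,3-dione, via alkylidene dione 22 (not isolated)
Conditions: Hantzsch ester, L-proline (20 mol %), CH2Cl2, rt
Reagents that add atoms: none
Why: Three-component reductive alkylation (Knoevenagel condensation, then Hantzsch ester transfer hydrogenation of the alkylidene dione): it forms C7–C8 with the C-selectivity that alkylation of the dione by an unactivated halide lacks, and only the aldehyde, not the C1 ketone, condenses.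

Step 14
Reactants: 23 2-[2-(2-endo-isopropyl-5-oxobicyclo[2.2.1]hept-1-yl)ethyl]cyclohexane-1,3-dione
Product: 24 2-[2-(2-endo-isopropyl-5-oxobicyclo[2.2.1]hept-1-yl)ethyl]-2-methylcyclohexane-1,3-dione
Conditions: MeI, K2CO3, acetone, reflux
Reagents that add atoms: iodomethane, CI
Why: C-methylation of the stabilised 2-alkyl-1,3-dione enolate with the small, soft electrophile installs the C8 methyl; C8 stays prochiral because its two carbonyl arms are still equal, and carbonate does not enolise C1.

Step 15
Reactants: 24 2-[2-(2-endo-isopropyl-5-oxobicyclo[2.2.1]hept-1-yl)ethyl]-2-methylcyclohexane-1,3-dione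
Product: 25 hydroxy diketone with (14S)-OH cis to the C8 methyl
Conditions: RuCl(p-cymene)[(S,S)-TsDPEN] (2 mol %), HCO2H/Et3N 5:2, CH2Cl2, rt
Reagents that add atoms: none
Why: Desymmetrising asymmetric transfer hydrogenation of a 2,2-disubstituted cyclohexane-1,3-dione: the catalyst fixes the new carbinol C14 as S, hydride adds axially and anti to the axial C8 methyl so that OH and methyl end cis, and only one of the two carbonyl groups meets both demands, which makes C8 a defined quaternary centre; the activated dione carbonyl should react well before the isolated ketone C1, and the hydroxy ketone formed is no longer activated.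

Step 16
Reactants: 25 hydroxy diketone with (14S)-OH cis to the C8 methyl
Product: 26 14-O-TBS ether of 25
Conditions: TBSOTf, 2,6-lutidine, CH2Cl2, −78 to 0 °C
Reagents that add atoms: tert-butyldimethylsilyl triflate, CC(C)(C)[Si](C)(C)OS(=O)(=O)C(F)(F)F
Why: Silyl ether formation on the hindered alcohol blocks alkoxide-driven retro-aldol opening of ring A, which would scramble C8 under the base of the next step.

Step 17
Reactants: 26 14-O-TBS ether of 25
Product: 28 14α-silyloxy tetracyclic 9(10)-en-1-one, via ketol 27 (not isolated)
Conditions: KOtBu (0.3 equiv), t-BuOH/THF, 50 °C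
Reagents that add atoms: none
Why: Intramolecular aldol condensation (6-enolexo-exo-trig): C10 is the only enolisable position of the C1 ketone (C2 is a bridgehead) and C9 the only carbonyl within six-membered reach, so exo attack of C10 on C9 and E1cB loss of water close ring B as the tetrasubstituted enone without touching C8.

Step 18
Reactants: 28 14α-silyloxy tetracyclic 9(10)-en-1-one
Product: 29 14α-hydroxy tetracyclic 9(10)-en-1-one
Conditions: HF·pyridine, THF, 0 °C to rt
Reagents that add atoms: none
Why: Fluoride-driven silyl ether cleavage under mildly acidic conditions leaves the enone untouched and avoids base on the free β-hydroxy-type system.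

Step 19
Reactants: 29 14α-hydroxy tetracyclic 9(10)-en-1-one
Product: 30 tetracyclic 9(10)-ene-1,14-dione
Conditions: Dess–Martin periodinane, NaHCO3, CH2Cl2, rt
Reagents that add atoms: none
Why: Dess–Martin oxidation returns the C14 ketone; the carbinol centre has done its work of fixing C8 and is given up.

Step 20
Reactants: 30 tetracyclic 9(10)-ene-1,14-dione
Product: 31 14-triflyloxy-9(10),13-dien-1-one
Conditions: KN(SiMe3)2, THF, −78 °C; then PhNTf2
Reagents that add atoms: N-phenylbis(trifluoromethanesulfonimide), O=S(=O)(N(c1ccccc1)S(=O)(=O)C(F)(F)F)C(F)(F)F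
Why: Kinetic enolate triflation: α-deprotonation of the saturated ketone at C13 (C8 is quaternary) is faster than γ-deprotonation of the enone at C11, and the enone has no α'-hydrogen.

Step 21
Reactants: 31 14-triflyloxy-9(10),13-dien-1-one
Product: 32 14-bromo-9(10),13-dien-1-one
Conditions: [Cp*Ru(MeCN)3]OTf (5 mol %), LiBr, THF, 60 °C
Reagents that add atoms: lithium bromide, [Li+].[Br-]
Why: Ruthenium-catalysed triflate-to-halide exchange of alkenyl triflates puts bromine on C14 without hydrazine or free halogen, both of which would attack the enone.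

Step 22
Reactants: 32 14-bromo-9(10),13-dien-1-one
Product: 33 14α-bromo-9(10)-en-1-one
Conditions: Mn(dpm)3 (10 mol %), PhSiH3, t-BuOOH, i-PrOH, rt
Reagents that add atoms: none
Why: Metal-hydride hydrogen atom transfer hydrogenation, a radical method that keeps the halogen of alkenyl halides: H adds to unhindered C13 and the α-bromo radical at C14 then takes hydrogen axially from the open β face (the α face carries the C8 methyl), so bromine ends equatorial (α), which is also the more stable epimer; the tetrasubstituted enone, whose β-carbon C9 sits next to quaternary C8, should react much more slowly.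

Step 23
Reactants: 33 14α-bromo-9(10)-en-1-one
Product: 34 14α-bromo-9(10)-ene-1,11-dione
Conditions: Rh2(cap)4 (1 mol %), t-BuOOH (70% aq.), CH2Cl2, 40 °C
Reagents that add atoms: tert-butyl hydroperoxide, CC(C)(C)OO
Why: Dirhodium caprolactamate/hydroperoxide allylic oxidation of an enone to the enedione: C11 is the only allylic CH2 (C5 and C8 are quaternary), so the oxygen enters there.

Step 24
Reactants: 34 14α-bromo-9(10)-ene-1,11-dione
Product: 35 14α-bromo-1,11-dione with 9β-H and 10α-H
Conditions: Zn dust, AcOH, rt to 50 °C
Reagents that add atoms: none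
Why: Zinc reduction of an enedione to the 1,4-diketone; both new centres are α to a carbonyl and equilibrate in warm acetic acid to the all-chair arrangement, with C9 exo on C10 (an endo C9 would collide with the endo isopropyl on C4) and H9 axial and anti to the C8 methyl (trans ring fusion), while the unactivated secondary bromide is not reduced.

Step 25
Reactants: 35 14α-bromo-1,11-dione with 9β-H and 10α-H
Product: 36 14α-bromo-11-triflyloxy-11-en-1-one
Conditions: KN(SiMe3)2 (1.05 equiv), THF, −78 °C; then PhNTf2
Reagents that add atoms: N-phenylbis(trifluoromethanesulfonimide), O=S(=O)(N(c1ccccc1)S(=O)(=O)C(F)(F)F)C(F)(F)F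
Why: Kinetic enolate triflation: C12–H2 is the only accessible acidic site (H9 is tertiary beside C8, H10 is the slowly exchanging endo hydrogen of a norbornanone, C2 is a bridgehead), and at −78 °C the enolate is trapped before it can displace the neopentyl-type bromide.

Step 26
Reactants: 36 14α-bromo-11-triflyloxy-11-en-1-one
Product: 37 14α-bromo-11-methyl-11-en-1-one
Conditions: Pd(PPh3)4 (5 mol %), Me2Zn, THF, 0 °C to rt
Reagents that add atoms: dimethylzinc, C[Zn]C
Why: Negishi cross-coupling of the alkenyl triflate brings in the C11 methyl as the C11=C12 alkene; dimethylzinc does not add to the C1 ketone, and the secondary alkyl bromide undergoes oxidative addition far more slowly than the triflate.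

Step 27
Reactants: 37 14α-bromo-11-methyl-11-en-1-one
Product: 38 14α-bromo-11-methyl-11-en-1-endo-ol
Conditions: NaBH4, MeOH/THF, 0 °C
Reagents that add atoms: none
Why: Borohydride reduction of a norbornanone without substituents on the one-carbon bridge occurs from the exo face, even with an exo group on the neighbouring carbon, so the C1 hydroxyl is endo; alkene and bromide are inert.

Step 28
Reactants: 38 14α-bromo-11-methyl-11-en-1-endo-ol
Product: 39 14α-bromo-1-endo-methoxy-11-methyl-11-ene
Conditions: NaH, MeI, THF/DMF, 0 °C to rt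
Reagents that add atoms: iodomethane, CI
Why: Williamson etherification with the smallest electrophile methylates the hindered endo alkoxide with retention at C1; the equatorial bromide has no antiperiplanar hydrogen, so elimination is slow.

Step 29
Reactants: 39 14α-bromo-1-endo-methoxy-11-methyl-11-ene
Product: 40 11β,12β-epoxide of 39
Conditions: mCPBA, NaHCO3, CH2Cl2, 0 °C
Reagents that add atoms: 3-chloroperoxybenzoic acid, OOC(=O)c1cccc(Cl)c1
Why: Prilezhaev epoxidation of the only alkene; the axial C8 methyl shields the α face of C11, so oxygen is delivered from the β face.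

Step 30
Reactants: 40 11β,12β-epoxide of 39
Product: 41 target CNP0130529.1
Conditions: HClO4 (cat.), THF/H2O, 0 °C to rt
Reagents that add atoms: water, O
Why: Acid-catalysed epoxide hydrolysis under the Fürst–Plattner rule: water attacks the tertiary carbon C11 from the α face with inversion while the epoxide oxygen stays on C12, an opening in which charge stabilisation and the diaxial requirement agree, giving 11α-OH (methyl equatorial) and 12β-OH.

Compound list
1 | dimethyl malonate | COC(=O)CC(=O)OC | starting material
2 | cis-1,4-dichlorobut-2-ene | ClC/C=C\CCl | starting material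
3 | dimethyl cyclopent-3-ene-1,1-dicarboxylate | COC(=O)C1(C(=O)OC)CC=CC1 | intermediate
4 | dimethyl (3S)-3-hydroxycyclopentane-1,1-dicarboxylate | O[C@H]1CCC(C(=O)OC)(C(=O)OC)C1 | intermediate
5 | methyl (1S,4R)-3-oxo-2-oxabicyclo[2.2.1]heptane-4-carboxylate | O=C1O[C@H]2CC[C@]1(C(=O)OC)C2 | intermediate
6 | lithium salt of the hydroxy half ester, OH cis to carboxylate (not isolated) | O[C@H]1CC[C@](C(=O)[O-])(C(=O)OC)C1.[Li+] | intermediate
7 | (1S)-1-(methoxycarbonyl)-3-oxocyclopentane-1-carboxylic acid | O=C1CC[C@](C(=O)O)(C(=O)OC)C1 | intermediate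
8 | TBS ester and TBS enol ether of 7 (not isolated) | CC(C)(C)[Si](C)(C)OC1=CC[C@](C(=O)O[Si](C)(C)C(C)(C)C)(C(=O)OC)C1 | intermediate
9 | (1S)-3-(tert-butyldimethylsilyloxy)-1-(methoxycarbonyl)cyclopent-3-ene-1-carboxylic acid | CC(C)(C)[Si](C)(C)OC1=CC[C@](C(=O)O)(C(=O)OC)C1 | intermediate
10 | acid chloride of 9 (not isolated) | CC(C)(C)[Si](C)(C)OC1=CC[C@](C(=O)Cl)(C(=O)OC)C1 | intermediate
11 | methyl (1S)-3-(tert-butyldimethylsilyloxy)-1-(diazoacetyl)cyclopent-3-ene-1-carboxylate | CC(C)(C)[Si](C)(C)OC1=CC[C@](C(=O)C=[N+]=[N-])(C(=O)OC)C1 | intermediate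
12 | methyl 1-(tert-butyldimethylsilyloxy)-3-oxotricyclo[2.2.1.0(2,6)]heptane-4-carboxylate (OTBS on C1, ketone C4, ester on apex C5) | CC(C)(C)[Si](C)(C)O[C@]12[C@@H]3C[C@](C(=O)[C@H]23)(C(=O)OC)C1 | intermediate
13 | isopropylmagnesium chloride | CC(C)[Mg]Cl | starting material
14 | C4 tertiary carbinol of the cage, isopropyl on the side away from OTBS (not isolated) | CC(C)(C)[Si](C)(C)O[C@]12[C@@H]3C[C@]([C@@](O)(C(C)C)[C@H]23)(C(=O)OC)C1 | intermediate
15 | methyl 2-isopropyl-5-oxobicyclo[2.2.1]hept-2-ene-1-carboxylate (C3=C4, C1 ketone) | O=C1C[C@@]2(C(=O)OC)C[C@@H]1C=C2C(C)C | intermediate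
16 | methyl 2-endo-isopropyl-5-oxobicyclo[2.2.1]heptane-1-carboxylate | O=C1C[C@@]2(C(=O)OC)C[C@@H]1C[C@H]2C(C)C | intermediate
17 | 4-(hydroxymethyl)-5-endo-isopropylbicyclo[2.2.1]heptan-2-endo-ol | O[C@@H]1C[C@@]2(CO)C[C@@H]1C[C@H]2C(C)C | intermediate
18 | 2-endo-isopropyl-5-oxobicyclo[2.2.1]heptane-1-carbaldehyde | O=C1C[C@@]2(C=O)C[C@@H]1C[C@H]2C(C)C | intermediate
19 | C6=C7 methyl enol ether, E/Z mixture (not isolated) | O=C1C[C@@]2(C=COC)C[C@@H]1C[C@H]2C(C)C | intermediate
20 | (2-endo-isopropyl-5-oxobicyclo[2.2.1]hept-1-yl)acetaldehyde | O=C1C[C@@]2(CC=O)C[C@@H]1C[C@H]2C(C)C | intermediate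
21 | cyclohexane-1,3-dione | O=C1CCCC(=O)C1 | starting material
22 | C7=C8 alkylidene dione (not isolated) | O=C1C[C@@]2(CC=C3C(=O)CCCC3=O)C[C@@H]1C[C@H]2C(C)C | intermediate
23 | 2-[2-(2-endo-isopropyl-5-oxobicyclo[2.2.1]hept-1-yl)ethyl]cyclohexane-1,3-dione | O=C1C[C@@]2(CCC3C(=O)CCCC3=O)C[C@@H]1C[C@H]2C(C)C | intermediate
24 | 2-methyl derivative of 23 (triketone, C8 prochiral) | O=C1C[C@@]2(CCC3(C)C(=O)CCCC3=O)C[C@@H]1C[C@H]2C(C)C | intermediate
25 | hydroxy diketone, (14S)-OH cis to the C8 methyl, C8 as in the target | O=C1C[C@@]2(CC[C@]3(C)[C@@H](O)CCCC3=O)C[C@@H]1C[C@H]2C(C)C | intermediate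
26 | 14-O-TBS ether of 25 | O=C1C[C@@]2(CC[C@]3(C)[C@@H](O[Si](C)(C)C(C)(C)C)CCCC3=O)C[C@@H]1C[C@H]2C(C)C | intermediate
27 | ketol, 9β-OH, 10α-H, trans-fused rings A and B (not isolated) | O=C1[C@H]2C[C@@H](C(C)C)[C@]3(CC[C@@]4(C)[C@](O)([C@H]13)CCC[C@@H]4O[Si](C)(C)C(C)(C)C)C2 | intermediate
28 | 14α-silyloxy tetracyclic 9(10)-en-1-one | O=C1[C@H]2C[C@@H](C(C)C)[C@]3(CC[C@@]4(C)C(=C13)CCC[C@@H]4O[Si](C)(C)C(C)(C)C)C2 | intermediate
29 | 14α-hydroxy tetracyclic 9(10)-en-1-one | O=C1[C@H]2C[C@@H](C(C)C)[C@]3(CC[C@@]4(C)C(=C13)CCC[C@@H]4O)C2 | intermediate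
30 | tetracyclic 9(10)-ene-1,14-dione | O=C1[C@H]2C[C@@H](C(C)C)[C@]3(CC[C@@]4(C)C(=C13)CCCC4=O)C2 | intermediate
31 | 14-triflyloxy-9(10),13-dien-1-one | O=C1[C@H]2C[C@@H](C(C)C)[C@]3(CC[C@@]4(C)C(=C13)CCC=C4OS(=O)(=O)C(F)(F)F)C2 | intermediate
32 | 14-bromo-9(10),13-dien-1-one | O=C1[C@H]2C[C@@H](C(C)C)[C@]3(CC[C@@]4(C)C(=C13)CCC=C4Br)C2 | intermediate
33 | 14α-bromo-9(10)-en-1-one (Br equatorial) | O=C1[C@H]2C[C@@H](C(C)C)[C@]3(CC[C@@]4(C)C(=C13)CCC[C@@H]4Br)C2 | intermediate
34 | 14α-bromo-9(10)-ene-1,11-dione | O=C1[C@H]2C[C@@H](C(C)C)[C@]3(CC[C@@]4(C)C(=C13)C(=O)CC[C@@H]4Br)C2 | intermediate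
35 | 14α-bromo-1,11-dione, 9β-H, 10α-H (C9 exo on C10) | O=C1[C@H]2C[C@@H](C(C)C)[C@]3(CC[C@@]4(C)[C@H]([C@H]13)C(=O)CC[C@@H]4Br)C2 | intermediate
36 | 14α-bromo-11-triflyloxy-11-en-1-one | O=C1[C@H]2C[C@@H](C(C)C)[C@]3(CC[C@@]4(C)[C@H]([C@H]13)C(OS(=O)(=O)C(F)(F)F)=CC[C@@H]4Br)C2 | intermediate
37 | 14α-bromo-11-methyl-11-en-1-one | O=C1[C@H]2C[C@@H](C(C)C)[C@]3(CC[C@@]4(C)[C@H]([C@H]13)C(C)=CC[C@@H]4Br)C2 | intermediate
38 | 14α-bromo-11-methyl-11-en-1-endo-ol | O[C@H]1[C@H]2C[C@@H](C(C)C)[C@]3(CC[C@@]4(C)[C@H]([C@H]13)C(C)=CC[C@@H]4Br)C2 | intermediate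
39 | 14α-bromo-1-endo-methoxy-11-methyl-11-ene | CO[C@H]1[C@H]2C[C@@H](C(C)C)[C@]3(CC[C@@]4(C)[C@H]([C@H]13)C(C)=CC[C@@H]4Br)C2 | intermediate
40 | 11β,12β-epoxide of 39 | CO[C@H]1[C@H]2C[C@@H](C(C)C)[C@]3(CC[C@@]4(C)[C@H]([C@H]13)[C@@]5(C)O[C@H]5C[C@@H]4Br)C2 | intermediate
41 | CNP0130529.1 | CO[C@H]1[C@H]2C[C@@H](C(C)C)[C@]3(CC[C@@]4(C)[C@H]([C@H]13)[C@](C)(O)[C@@H](O)C[C@@H]4Br)C2 | target

Total step count: 30. Longest linear sequence: 30 steps (from 1 and 2; 13 and 21 enter as bought reagents).

Steps most likely to fail

Step 15. Three things can go wrong: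
- competing reduction of the C1 ketone;
- over-reduction to the diol;
- poor discrimination between the two dione carbonyl groups, which would erode C8.

The fallback sets out from 24 and comes back at 30. The reduction, protection, deprotection and re-oxidation are dropped, and 24 is cyclised directly with KOtBu in t-BuOH/THF. The aldol condensation itself then differentiates the two carbonyl groups under the influence of the enantiopure norbornane. This should give 30 together with its C8 epimer, the 8-epi ene-dione F1. The two are diastereomers and are separated by chromatography. The detour is four steps shorter but costs material, because the cis-ketol pathway that leads to F1 may well be preferred.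

Step 22. Three things can go wrong:
- loss of bromine by radical or hydride pathways;
- competing conjugate reduction of the enone;
- hydrogen delivery from the wrong face.

The fallback sets out from 30 and comes back at 33, replacing steps 20 to 22 by an ionic route. LiBH(s-Bu)3 in THF at −78 °C attacks the C14 ketone along the equatorial trajectory and should give the axial alcohol, the 14β-hydroxy enone F2. Appel bromination (PPh3, CBr4, CH2Cl2) then replaces the axial oxygen with inversion to give the equatorial bromide 33. Substitution next to the quaternary C8 is slow and competes with elimination, which is why this is the reserve and not the main line.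

Step 8. Three things can go wrong:
- β-hydride transfer from the isopropyl reagent to the hindered ketone;
- retro-aldol opening of the β-alkoxy ester;
- attack at the ester.

The fallback sets out from 12 and comes back at 16, and brings the three carbons in as an sp2 nucleophile without β-hydrogen. CH2=C(CH3)MgBr with CeCl3 in THF at −78 °C should give the isopropenyl carbinol F3. This ionises even more readily in 1 M HCl/THF and fragments at C1–C3 to the dienone ester F4. Hydrogenation (H2, Pd/C, EtOAc) then saturates both C=C bonds, the ring alkene from the exo face, and gives 16 directly.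

Further compounds
F1 | step 15 | 8-epi tetracyclic 9(10)-ene-1,14-dione | O=C1[C@H]2C[C@@H](C(C)C)[C@]3(CC[C@]4(C)C(=C13)CCCC4=O)C2
F2 | step 22 | 14β-hydroxy tetracyclic 9(10)-en-1-one | O=C1[C@H]2C[C@@H](C(C)C)[C@]3(CC[C@@]4(C)C(=C13)CCC[C@H]4O)C2
F3 | step 8 | C4 isopropenyl carbinol of the cage | CC(C)(C)[Si](C)(C)O[C@]12[C@@H]3C[C@]([C@@](O)(C(C)=C)[C@H]23)(C(=O)OC)C1
F4 | step 8 | methyl 2-isopropenyl-5-oxobicyclo[2.2.1]hept-2-ene-1-carboxylate | O=C1C[C@@]2(C(=O)OC)C[C@@H]1C=C2C(C)=C
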